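## The problem

Compound 18 is built from two 2-(2-phenylethyl)chromones joined by one biaryl bond between C6 and C5'. Unit A is a 7-hydroxychromone and unit B (primed locants) an 8-hydroxychromone. There is no stereocentre. The biaryl axis has only two non-hydrogen ortho groups (the C7 hydroxyl and the ring-fusion carbon C4a'), so it is not expected to be configurationally stable and no stereocontrol is needed. The sensitive parts are the two γ-pyranone rings, which open in hot aqueous hydroxide and accept nucleophiles at C2 and C2', and the two phenols, which must stay masked until the end. Pyranone A is routine, because ring A has the resorcinol pattern of an ortho-hydroxyacetophenone, and the C6–C5' bond is an ordinary cross-coupling. The difficulty is in ring B: C4a' must carry the carbonyl carbon C4', yet it is wedged between the C5' aryl group and C8a' and lies meta to the C8' oxygen. Any electrophilic acylation would go to C6' or C7' instead. What opens a way is that O1' sits on C8a', directly beside C4a', while the other neighbour of C8a', C8', already carries oxygen. A three-carbon unit hung on O1' as a propargyl ether can therefore be handed to C4a' by a [3,3] shift, and C4a' is the only ortho carbon at which the ring can rearomatise.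

## Retrosynthesis

**18 from 17.** The two O–CH3 bonds are cut last. Methyl ethers are chosen for both phenols because they must pass NaH, hot acid, a palladium coupling, 190 °C and electrophilic bromine. Benzyl ethers would need a hydrogenolysis that endangers the pyranone double bonds, and silyl ethers would not survive the basic and thermal steps. The forward step is a double BBr3 cleavage on the bis-methyl ether 17, which chromones tolerate.

**17 from 14 through 15 and 16.** Pyranone B is traced back to the 2H-chromene 14, which lacks the C4' oxygen and the C2'=C3' unsaturation. Bromohydrin 15 places water at benzylic C4', where the cation is stabilised by ring B and O1'. Oxidation gives bromoketone 16, and loss of HBr gives 17. The bromine introduced with the oxygen is the leaving group that later creates the C2'=C3' bond, so oxygenation and dehydrogenation are coupled. A Wacker-type oxidation followed by dehydrogenation would be one step shorter, but the site of hydroxypalladation on a cyclic styrene is less secure, so it is not relied on. All stereocentres of 14 to 16 are erased in 17.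

**14 from 10 (key disconnection).** The C4'–C4a' bond is cut and the pyran ring is opened to the aryl propargyl ether 10, in which O1'–C2' is a plain ether bond. Neighbouring options are weaker: Friedel–Crafts acylation avoids C4a', and a Fries shift of an O1' ester could also go para to C6'. The [3,3] shift is strictly ortho-specific, needs no electronic activation at C4a', and has only one ortho carbon where it can end productively. The precursor 10 is a phenol ether of a finished unit A. The forward reaction must tolerate the crowded site next to the C5' aryl group.

**10 from 7 and 9.** The O1'–C2' ether bond is cut to phenol 7 and racemic alkynol 9. A Mitsunobu reaction joins them under neutral conditions that leave pyranone A alone. The terminal alkyne is introduced only after the palladium step.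

**9 from 8.** The C2'–C3' bond of the alkynol is cut to 3-phenylpropanal 8 and ethynylmagnesium bromide.

**7 from 5 and 6.** The C6–C5' biaryl bond is cut to bromochromone 5 and (3-hydroxy-4-methoxyphenyl)boronic acid 6. This polarity is chosen because the bromine comes with the acetophenone starting material and 6 carries the free phenol needed in the next step, so no borylation and no protecting group are needed.

**5 from 2 and 3, and 2 from 1.** Pyranone A is cut at C2–C3 and O1–C2 to the ortho-hydroxyacetophenone 2 and ethyl 3-phenylpropanoate 3, through diketone 4. Compound 2 comes from bromoresacetophenone 1 by methylation of the 4-hydroxyl, the one not chelated to the carbonyl group.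

## Roads not taken

**Alternative 1:** Ring B is cut at both C6–C5' and C4a'–C4' on the aryne 3,4-dimethoxybenzyne A2. In the forward step A2 is generated by loss of LiF from an ortho-lithiated aryl fluoride. The Grignard reagent (2,4-dimethoxyphenyl)magnesium bromide A3 adds at the aryne carbon remote from the methoxy group, and the arylmagnesium left at C4a' is acylated by the Weinreb amide N-methoxy-N-methyl-5-phenylpent-2-ynamide A4 to give ynone A1.
- Merits: the two hardest bonds of ring B form in one flask, and C4' arrives at the ketone oxidation level with the whole C2' side chain. Pyranone B then needs only a selective demethylation and a ring closure. This is better than the chosen plan, which spends three steps adjusting the oxidation level after the key step.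
- Weak points: in a three-component aryne relay the excess A3 meets both A4 and the product A1, and both accept conjugate addition. Acylation of a 2,6-disubstituted arylmagnesium is slow. After A1, ring A has neither its C4 carbon nor a pyranone, so a Friedel–Crafts acylation and a strongly basic Claisen condensation must be run beside an ynone or a finished pyranone B, and four methyl ethers must be told apart.
- Comparison: the chosen plan arrives at the key step with unit A complete and builds only one pyranone afterwards. Against the aryne route's oxidation-state economy it sets a Suzuki coupling and a pericyclic cascade whose site selectivity is built into the substrate.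

**Alternative 2:** Benzene ring A is taken apart into the diazo enone A6, carried on the ring B arene, and ethoxyethyne A7. Irradiation of A6 gives a vinylketene by Wolff rearrangement, which adds A7 in a [2+2] sense. Heating opens the four-membered ring and closes the six-membered ring to the phenol A5.
- Merits: the substitution pattern of ring A is fixed by mechanism, no cross-coupling of two arenes is needed, and the C7 hydroxyl emerges free and distinct from the ethers.
- Weak points: A5 contains neither pyranone. Ring A still needs its C4 carbon by a later acylation and cleavage of the ethyl ether. The ring B ester must be homologated to a diketone or ynone. The ester and the free phenol face each other across the biaryl bond and are set up to lactonise. The route also does not answer the ring B question: the carbon on C4a' must already be present in A6, so the contiguous substitution of ring B has to be bought or built beforehand. A diazo ketone, a photochemical step and a volatile alkoxyalkyne add practical burden.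
- Comparison: it is better only in avoiding palladium and in differentiating O7. The chosen plan needs no such differentiation, because both ethers fall together at the end, and it is much shorter after the key step.

**Alternative 3:** Benzene ring A is cut at C4a–C5. The precursor A9 is a 4-pyranone carrying a 2-oxoalkyl side chain with an aryl-substituted methoxymethylene ketone. Under acid the side-chain ketone enolises toward the pyranone, C4a attacks the methoxymethylene carbon, and loss of methanol aromatises ring A to A8, which is the 8'-O-methyl ether of the target.
- Merits: this is the most convergent finish. Both pyranones are in place, the C7 hydroxyl is formed free, nothing is oxidised or reduced afterwards, and one demethylation remains. If A9 were in hand, this would be clearly shorter than the four steps that follow the key step of the chosen plan.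
- Weak points: the weight falls on A9. It requires a complete unit B with a carbon substituent at C5', so the C4a'–C4' problem is only moved into the precursor synthesis. The methoxymethylene group must be installed at the aryl-bearing carbon and not at the more acidic methylene between ketone and pyranone. The ring closure relies on a weakly nucleophilic pyranone C–H, and the enol oxygen can close on the same carbon instead.
- Comparison: the chosen plan is longer at the end, but every intermediate is reached by standard reactions and the one demanding bond is made by a reaction that cannot choose another site.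

Key step: step 6

## Route

Assumption: (3-hydroxy-4-methoxyphenyl)boronic acid 6 is taken as a purchased building block. All sp3 centres created on the way are racemic and are removed before the target is reached.

Step 1
Reactants: 1 1-(5-bromo-2,4-dihydroxyphenyl)ethanone
Product: 2 1-(5-bromo-2-hydroxy-4-methoxyphenyl)ethanone
Conditions: MeI (1.1 equiv), K2CO3 (1.1 equiv), acetone, 56 °C
Reagents that add atoms: iodomethane, CI
Why: Williamson methylation; the 2-hydroxyl is hydrogen-bonded to the acetyl carbonyl and much less nucleophilic, so the 4-hydroxyl is alkylated selectively, as in the classical preparation of paeonol-type ethers.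

Step 2
Reactants: 2 1-(5-bromo-2-hydroxy-4-methoxyphenyl)ethanone; 3 ethyl 3-phenylpropanoate
Product: 5 6-bromo-7-methoxy-2-(2-phenylethyl)chromen-4-one, via 1,3-diketone 4 (not isolated)
Conditions: NaH (4 equiv), THF, 65 °C; then conc. HCl, MeOH, 65 °C
Reagents that add atoms: none
Why: Crossed Claisen condensation of the phenoxide-enolate dianion of 2 with the ester gives the 1,3-diketone, and acid-catalysed cyclodehydration closes the γ-pyranone; this is the standard entry to 2-(2-phenylethyl)chromones.

Step 3
Reactants: 5 6-bromo-7-methoxy-2-(2-phenylethyl)chromen-4-one; 6 (3-hydroxy-4-methoxyphenyl)boronic acid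
Product: 7 6-(3-hydroxy-4-methoxyphenyl)-7-methoxy-2-(2-phenylethyl)chromen-4-one
Conditions: Pd(dppf)Cl2 (5 mol %), K2CO3, 1,4-dioxane/H2O, 90 °C
Reagents that add atoms: none
Why: Suzuki–Miyaura coupling; the electron-poor C6–Br bond adds readily to zerovalent palladium, the free phenol of 6 is tolerated under carbonate, and the mild base leaves the pyranone closed.

Step 4
Reactants: 8 3-phenylpropanal
Product: 9 5-phenylpent-1-yn-3-ol (racemic)
Conditions: HC≡CMgBr (0.5 M in THF), THF, 0 °C; aq. NH4Cl
Reagents that add atoms: ethynylmagnesium bromide, C#C[Mg]Br
Why: Grignard 1,2-addition of the acetylide to the aldehyde; the new carbinol centre is formed racemic, which is sufficient because it is destroyed later.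

Step 5
Reactants: 7 6-(3-hydroxy-4-methoxyphenyl)-7-methoxy-2-(2-phenylethyl)chromen-4-one; 9 5-phenylpent-1-yn-3-ol (racemic)
Product: 10 7-methoxy-6-[4-methoxy-3-(5-phenylpent-1-yn-3-yloxy)phenyl]-2-(2-phenylethyl)chromen-4-one (racemic)
Conditions: PPh3, DIAD, THF, 0 °C to rt
Reagents that add atoms: none
Why: Mitsunobu etherification; the guaiacol-type phenol is acidic enough to protonate the betaine and displaces the activated secondary propargylic oxygen by SN2, and the neutral conditions leave the pyranone and the alkyne untouched.

Step 6
Reactants: 10 7-methoxy-6-[4-methoxy-3-(5-phenylpent-1-yn-3-yloxy)phenyl]-2-(2-phenylethyl)chromen-4-one (racemic)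
Product: 14 7-methoxy-6-[8-methoxy-2-(2-phenylethyl)-2H-chromen-5-yl]-2-(2-phenylethyl)chromen-4-one (racemic), via allenyl cyclohexadienone 11 (not isolated), via ortho-allenylphenol 12 (not isolated), via dienyl quinone methide 13 (not isolated)
Conditions: PhNEt2 (degassed), 190 °C, sealed tube
Reagents that add atoms: none
Why: Heating triggers an aromatic propargyl Claisen rearrangement: the alkyne terminus C4' bonds to C4a' as the O1'–C2' ether bond breaks, giving allenyl cyclohexadienone 11. Enolisation restores the arene in allenylphenol 12, and a 1,5-hydrogen shift from the phenol to the central allene carbon gives the (Z)-dienyl ortho-quinone methide 13. A thermal, disrotatory oxa-6π-electrocyclisation then re-forms O1'–C2' and closes the six-membered pyran ring of unit B as the 2H-chromene. The closest known reaction type is the thermal conversion of aryl propargyl ethers into 2H-chromenes in N,N-dialkylanilines, which accepts secondary propargylic carbons and terminal alkynes. The step needs site selectivity between the two ortho carbons, and the substrate secures it: a shift to the methoxy-bearing C8' gives a dienone that cannot enolise and can only revert, whereas C4a' carries the hydrogen needed for rearomatisation. Because the shift is concerted and intramolecular it needs no nucleophilicity at C4a' and should tolerate the twisted aryl group at C5'. The C2' stereocentre is formed racemic with no controlling element, which is acceptable because it becomes sp2 in step 9. No fluoride or strong base is added, so that phenol 12 is not diverted into a benzofuran.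

Step 7
Reactants: 14 7-methoxy-6-[8-methoxy-2-(2-phenylethyl)-2H-chromen-5-yl]-2-(2-phenylethyl)chromen-4-one (racemic)
Product: 15 6-[3-bromo-4-hydroxy-8-methoxy-2-(2-phenylethyl)-3,4-dihydro-2H-chromen-5-yl]-7-methoxy-2-(2-phenylethyl)chromen-4-one (3',4'-trans, mixture of racemic C2' epimers)
Conditions: NBS (1.05 equiv), DMSO/THF/H2O, 0 °C, dark
Reagents that add atoms: N-bromosuccinimide, O=C1CCC(=O)N1Br; water, O
Why: Bromohydrin formation, a standard reaction of 2H-chromenes; the bromonium ion on the electron-rich styrenyl C3'=C4' bond is opened by water at benzylic C4', where the charge is stabilised by ring B and O1'. Anti addition sets the 3',4'-trans relation and bromine is expected to enter mainly anti to the C2' side chain; none of these centres survives.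

Step 8
Reactants: 15 6-[3-bromo-4-hydroxy-8-methoxy-2-(2-phenylethyl)-3,4-dihydro-2H-chromen-5-yl]-7-methoxy-2-(2-phenylethyl)chromen-4-one
Product: 16 6-[3-bromo-8-methoxy-4-oxo-2-(2-phenylethyl)-2,3-dihydrochromen-5-yl]-7-methoxy-2-(2-phenylethyl)chromen-4-one (mixture of racemic diastereomers)
Conditions: DMP (1.3 equiv), CH2Cl2, 0 °C to rt
Reagents that add atoms: none
Why: Dess–Martin oxidation of the secondary benzylic alcohol to the ketone under near-neutral conditions that do not displace the adjacent bromide.

Step 9
Reactants: 16 6-[3-bromo-8-methoxy-4-oxo-2-(2-phenylethyl)-2,3-dihydrochromen-5-yl]-7-methoxy-2-(2-phenylethyl)chromen-4-one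
Product: 17 7-methoxy-6-[8-methoxy-4-oxo-2-(2-phenylethyl)chromen-5-yl]-2-(2-phenylethyl)chromen-4-one
Conditions: DBU (2 equiv), THF, rt
Reagents that add atoms: none
Why: Base-induced dehydrobromination of a 3-bromochroman-4-one, the classical way to a chromone; C3' epimerises through the enolate so that either diastereomer can reach the anti-periplanar arrangement for E2 loss of HBr, driven by formation of the conjugated γ-pyranone.

Step 10
Reactants: 17 7-methoxy-6-[8-methoxy-4-oxo-2-(2-phenylethyl)chromen-5-yl]-2-(2-phenylethyl)chromen-4-one
Product: 18 7-hydroxy-6-[8-hydroxy-4-oxo-2-(2-phenylethyl)chromen-5-yl]-2-(2-phenylethyl)chromen-4-one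
Conditions: BBr3 (6 equiv), CH2Cl2, −78 °C to rt; then H2O
Reagents that add atoms: none
Why: Lewis-acid cleavage of aryl methyl ethers by BBr3 (bromide attacks the methyl group of the boron-bound ether); excess reagent allows for binding to the two pyranone carbonyls, and chromones are known to survive these conditions.

## Compound list

1 | 1-(5-bromo-2,4-dihydroxyphenyl)ethanone | CC(=O)c1cc(Br)c(O)cc1O | starting material
2 | 1-(5-bromo-2-hydroxy-4-methoxyphenyl)ethanone | CC(=O)c1cc(Br)c(OC)cc1O | intermediate
3 | ethyl 3-phenylpropanoate | CCOC(=O)CCc1ccccc1 | starting material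
4 | 1-(5-bromo-2-hydroxy-4-methoxyphenyl)-5-phenylpentane-1,3-dione | COc1cc(O)c(C(=O)CC(=O)CCc2ccccc2)cc1Br | intermediate
5 | 6-bromo-7-methoxy-2-(2-phenylethyl)chromen-4-one | COc1cc2oc(CCc3ccccc3)cc(=O)c2cc1Br | intermediate
6 | (3-hydroxy-4-methoxyphenyl)boronic acid | COc1ccc(B(O)O)cc1O | starting material
7 | 6-(3-hydroxy-4-methoxyphenyl)-7-methoxy-2-(2-phenylethyl)chromen-4-one | COc1cc2oc(CCc3ccccc3)cc(=O)c2cc1-c1ccc(OC)c(O)c1 | intermediate
8 | 3-phenylpropanal | O=CCCc1ccccc1 | starting material
9 | 5-phenylpent-1-yn-3-ol (racemic) | C#CC(O)CCc1ccccc1 | intermediate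
10 | 7-methoxy-6-[4-methoxy-3-(5-phenylpent-1-yn-3-yloxy)phenyl]-2-(2-phenylethyl)chromen-4-one (racemic) | COc1cc2oc(CCc3ccccc3)cc(=O)c2cc1-c1ccc(OC)c(OC(CCc2ccccc2)C#C)c1 | intermediate
11 | 7-methoxy-6-[4-methoxy-5-oxo-6-(5-phenylpenta-1,2-dien-1-yl)cyclohexa-1,3-dien-1-yl]-2-(2-phenylethyl)chromen-4-one (stereoisomer mixture) | COC1=CC=C(c2cc3c(=O)cc(CCc4ccccc4)oc3cc2OC)C(C=C=CCCc2ccccc2)C1=O | intermediate
12 | 6-[3-hydroxy-4-methoxy-2-(5-phenylpenta-1,2-dien-1-yl)phenyl]-7-methoxy-2-(2-phenylethyl)chromen-4-one (racemic allene) | COc1ccc(-c2cc3c(=O)cc(CCc4ccccc4)oc3cc2OC)c(C=C=CCCc2ccccc2)c1O | intermediate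
13 | 7-methoxy-6-[4-methoxy-5-oxo-6-(5-phenylpent-2-en-1-ylidene)cyclohexa-1,3-dien-1-yl]-2-(2-phenylethyl)chromen-4-one (chain double bond Z, ylidene chain syn to the ring carbonyl) | COC1=CC=C(c2cc3c(=O)cc(CCc4ccccc4)oc3cc2OC)/C(=C/C=C\CCc2ccccc2)C1=O | intermediate
14 | 7-methoxy-6-[8-methoxy-2-(2-phenylethyl)-2H-chromen-5-yl]-2-(2-phenylethyl)chromen-4-one (racemic) | COc1cc2oc(CCc3ccccc3)cc(=O)c2cc1-c1ccc(OC)c2OC(CCc3ccccc3)C=Cc12 | intermediate
15 | 6-[3-bromo-4-hydroxy-8-methoxy-2-(2-phenylethyl)-3,4-dihydro-2H-chromen-5-yl]-7-methoxy-2-(2-phenylethyl)chromen-4-one (3',4'-trans, mixture of racemic C2' epimers) | COc1cc2oc(CCc3ccccc3)cc(=O)c2cc1-c1ccc(OC)c2OC(CCc3ccccc3)C(Br)C(O)c12 | intermediate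
16 | 6-[3-bromo-8-methoxy-4-oxo-2-(2-phenylethyl)-2,3-dihydrochromen-5-yl]-7-methoxy-2-(2-phenylethyl)chromen-4-one (mixture of racemic diastereomers) | COc1cc2oc(CCc3ccccc3)cc(=O)c2cc1-c1ccc(OC)c2OC(CCc3ccccc3)C(Br)C(=O)c12 | intermediate
17 | 7-methoxy-6-[8-methoxy-4-oxo-2-(2-phenylethyl)chromen-5-yl]-2-(2-phenylethyl)chromen-4-one | COc1cc2oc(CCc3ccccc3)cc(=O)c2cc1-c1ccc(OC)c2oc(CCc3ccccc3)cc(=O)c12 | intermediate
18 | 7-hydroxy-6-[8-hydroxy-4-oxo-2-(2-phenylethyl)chromen-5-yl]-2-(2-phenylethyl)chromen-4-one | O=c1cc(CCc2ccccc2)oc2cc(O)c(-c3ccc(O)c4oc(CCc5ccccc5)cc(=O)c34)cc12 | target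

## Step count and risks

Total step count: 10. Longest linear sequence: 9 steps (steps 1, 2, 3, 5, 6, 7, 8, 9 and 10, from 1); step 4 is a one-step side branch.

**Step 6 (key step).** The most likely failure is a slow [3,3] shift at the crowded C4a' position. The reversible shift toward C8' could then leak into irreversible cycloadditions of the blocked dienone, or the terminal alkyne could oligomerise at the temperature needed. The fallback changes the order of events so that the cascade runs on a small bromoarene before the biaryl bond exists. It sets out from 9 and 5 and comes back at 14. Commercial 5-bromo-2-methoxyphenol F1 would be etherified with 9 under Mitsunobu conditions to 4-bromo-1-methoxy-2-(5-phenylpent-1-yn-3-yloxy)benzene F2. Heating F2 in N,N-diethylaniline should give 5-bromo-8-methoxy-2-(2-phenylethyl)-2H-chromene F3, where a bromine atom replaces the chromonyl group beside C4a' and the substrate is cheap enough to be forced. Bromide 5 would be converted with B2pin2, Pd(dppf)Cl2 and KOAc into 7-methoxy-2-(2-phenylethyl)-6-(4,4,5,5-tetramethyl-1,3,2-dioxaborolan-2-yl)chromen-4-one F4. Suzuki coupling of F3 with F4 (Pd(dppf)Cl2, K2CO3) would give 14.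

**Step 7.** Electrophilic bromine may be consumed by aromatic substitution on the electron-rich ring B (C6', para to O1') or at C8 or C3 of unit A, in competition with addition to the chromene double bond. The fallback avoids electrophilic halogen. It sets out from 14 and comes back at 17. Mukaiyama hydration (Co(acac)2, PhSiH3, O2, THF) proceeds through the benzylic C4' radical and should give 6-[4-hydroxy-8-methoxy-2-(2-phenylethyl)-3,4-dihydro-2H-chromen-5-yl]-7-methoxy-2-(2-phenylethyl)chromen-4-one F5. Dess–Martin oxidation would give the chromanone 7-methoxy-6-[8-methoxy-4-oxo-2-(2-phenylethyl)-2,3-dihydrochromen-5-yl]-2-(2-phenylethyl)chromen-4-one F6. Dehydrogenation with IBX in DMSO at 70 °C would give 17.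

**Step 5.** With a secondary propargylic alcohol the Mitsunobu reaction may suffer SN2' attack (allenyl ether formation) or elimination to an enyne, and the hindered alkoxyphosphonium ion may be displaced slowly. The fallback replaces redox activation by a preformed leaving group. It sets out from 9 and comes back at 10. MsCl and Et3N would convert 9 into 5-phenylpent-1-yn-3-yl methanesulfonate F7, which would alkylate phenol 7 with K2CO3 in DMF.

**Step 2.** The intermolecular Claisen condensation may be undercut by self-condensation of ester 3 or by incomplete acylation of the dianion, leaving 2 unchanged. The fallback makes the C–C bond intramolecularly (Baker–Venkataraman). It sets out from 2 and comes back at 5 through 4. The phenol of 2 would be acylated with 3-phenylpropanoyl chloride F8 in pyridine to 2-acetyl-4-bromo-5-methoxyphenyl 3-phenylpropanoate F9. KOtBu in THF would move the acyl group to the enolate carbon to give 4, and HCl in MeOH would close the ring as in step 2.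

## Further compounds

F1 | step 6 | 5-bromo-2-methoxyphenol | COc1ccc(Br)cc1O
F2 | step 6 | 4-bromo-1-methoxy-2-(5-phenylpent-1-yn-3-yloxy)benzene (racemic) | COc1ccc(Br)cc1OC(CCc1ccccc1)C#C
F3 | step 6 | 5-bromo-8-methoxy-2-(2-phenylethyl)-2H-chromene (racemic) | COc1ccc(Br)c2C=CC(CCc3ccccc3)Oc12
F4 | step 6 | 7-methoxy-2-(2-phenylethyl)-6-(4,4,5,5-tetramethyl-1,3,2-dioxaborolan-2-yl)chromen-4-one | COc1cc2oc(CCc3ccccc3)cc(=O)c2cc1B1OC(C)(C)C(C)(C)O1
F5 | step 7 | 6-[4-hydroxy-8-methoxy-2-(2-phenylethyl)-3,4-dihydro-2H-chromen-5-yl]-7-methoxy-2-(2-phenylethyl)chromen-4-one (mixture of racemic diastereomers) | COc1cc2oc(CCc3ccccc3)cc(=O)c2cc1-c1ccc(OC)c2OC(CCc3ccccc3)CC(O)c12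
F6 | step 7 | 7-methoxy-6-[8-methoxy-4-oxo-2-(2-phenylethyl)-2,3-dihydrochromen-5-yl]-2-(2-phenylethyl)chromen-4-one (racemic) | COc1cc2oc(CCc3ccccc3)cc(=O)c2cc1-c1ccc(OC)c2OC(CCc3ccccc3)CC(=O)c12
F7 | step 5 | 5-phenylpent-1-yn-3-yl methanesulfonate (racemic) | CS(=O)(=O)OC(CCc1ccccc1)C#C
F8 | step 2 | 3-phenylpropanoyl chloride | O=C(Cl)CCc1ccccc1
F9 | step 2 | 2-acetyl-4-bromo-5-methoxyphenyl 3-phenylpropanoate | COc1cc(OC(=O)CCc2ccccc2)c(C(C)=O)cc1Br
A1 | alternative 1 | 1-[6-(2,4-dimethoxyphenyl)-2,3-dimethoxyphenyl]-5-phenylpent-2-yn-1-one | COc1ccc(-c2ccc(OC)c(OC)c2C(=O)C#CCCc2ccccc2)c(OC)c1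
A2 | alternative 1 | 3,4-dimethoxybenzyne | COC1=C(OC)C=CC#C1
A3 | alternative 1 | (2,4-dimethoxyphenyl)magnesium bromide | COc1ccc([Mg]Br)c(OC)c1
A4 | alternative 1 | N-methoxy-N-methyl-5-phenylpent-2-ynamide | CON(C)C(=O)C#CCCc1ccccc1
A5 | alternative 2 | methyl 6-(4-ethoxy-2-hydroxyphenyl)-2,3-dimethoxybenzoate | COC(=O)c1c(OC)c(OC)ccc1-c1ccc(OCC)cc1O
A6 | alternative 2 | methyl 6-[(E)-4-diazo-3-oxobut-1-enyl]-2,3-dimethoxybenzoate | COC(=O)c1c(OC)c(OC)ccc1/C=C/C(=O)C=[N+]=[N-]
A7 | alternative 2 | ethoxyethyne | CCOC#C
A8 | alternative 3 | 7-hydroxy-6-[8-methoxy-4-oxo-2-(2-phenylethyl)chromen-5-yl]-2-(2-phenylethyl)chromen-4-one | O=c1cc(CCc2ccccc2)oc2cc(O)c(-c3ccc(OC)c4oc(CCc5ccccc5)cc(=O)c34)cc12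
A9 | alternative 3 | 8-methoxy-5-{1-methoxy-3-oxo-4-[4-oxo-6-(2-phenylethyl)-4H-pyran-2-yl]but-1-en-2-yl}-2-(2-phenylethyl)chromen-4-one | COC=C(c1ccc(OC)c2oc(CCc3ccccc3)cc(=O)c12)C(=O)Cc1cc(=O)cc(CCc2ccccc2)o1
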